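**Retrosynthetic overview**
- Manuifolin D ⇐ reductive opening of the O11–C11a bond of a fully substituted (6aR,11aR)-pterocarpan (sulfonate cleavage, p-quinone methide, hydride). The pterocarpan ring keeps the future 2'-OH masked while the B ring is dressed.
- B-ring substituents ⇐ O-prenylation, aromatic Claisen rearrangement (gives the 1,1-dimethylallyl group at C8), second O-prenylation of a 9-hydroxypterocarpan 3-tosylate.
- Pterocarpan ⇐ one flask from an acyclic deoxybenzoin: C1 insertion with chromone closure (pyran ring), Ru transfer hydrogenation with dynamic kinetic resolution (sets C3), acid MOM removal with SN1 closure (dihydrofuran ring).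
- Deoxybenzoin ⇐ Pd α-arylation of 2-hydroxy-4-tosyloxyacetophenone with 1-bromo-2,4-bis(methoxymethoxy)benzene.
- Ring order: pyran ring first, dihydrofuran ring second in the same operation; the dihydrofuran is opened again in the last step.

Assumption: the (R,R)-TsDPEN–Ru catalyst is taken to give the (4R)-carbinol, as it does with chroman-4-one; if the sense proves opposite, the (S,S) catalyst is used.

**Step 1**
Reactants: 1 2,4-dihydroxyacetophenone
Product: 2 4-acetyl-3-hydroxyphenyl 4-methylbenzenesulfonate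
Conditions: TsCl (1.05 equiv), K2CO3 (1.1 equiv), acetone, 0 °C to rt
Reagents that add atoms: p-toluenesulfonyl chloride, Cc1ccc(cc1)S(=O)(=O)Cl
Why: Chemoselective O-sulfonylation, because the 2-OH is locked in a hydrogen bond to the acetyl group and only the more acidic 4-OH is deprotonated by carbonate; no stereocentre is involved.

**Step 2**
Reactants: 3 4-bromoresorcinol
Product: 4 1-bromo-2,4-bis(methoxymethoxy)benzene
Conditions: NaH (2.4 equiv), MOMCl (2.4 equiv), DMF, 0 °C to rt
Reagents that add atoms: chloromethyl methyl ether, COCCl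
Why: Williamson-type O-alkylation (MOM protection) of both phenoxides, which masks the future 2'-OH so that later carbonyl intermediates cannot close to benzofurans.

**Step 3**
Reactants: 2 4-acetyl-3-hydroxyphenyl 4-methylbenzenesulfonate; 4 1-bromo-2,4-bis(methoxymethoxy)benzene
Product: 5 4-{[2,4-bis(methoxymethoxy)phenyl]acetyl}-3-hydroxyphenyl 4-methylbenzenesulfonate
Conditions: Pd2(dba)3 (2.5 mol%), t-Bu3P·HBF4 (6 mol%), LiHMDS (3.3 equiv), THF, 50 °C; aq. NH4Cl
Reagents that add atoms: none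
Why: Pd-catalysed ketone α-arylation (Buchwald–Hartwig–Miura type) of the phenoxide/enolate dianion of 2, with the t-Bu3P–Pd catalyst inserting into C–Br much faster than into the aryl tosylate and the MOM ethers inert to the amide base.

**Step 4**
Reactants: 5 4-{[2,4-bis(methoxymethoxy)phenyl]acetyl}-3-hydroxyphenyl 4-methylbenzenesulfonate
Product: 11 (6aR,11aR)-9-hydroxy-6a,11a-dihydro-6H-[1]benzofuro[3,2-c]chromen-3-yl 4-methylbenzenesulfonate, via enaminone 6 (not isolated), via isoflavone 7 (not isolated), via isoflavanone 8 (not isolated), via cis-isoflavan-4-ol 9 (not isolated), via triol 10 (not isolated)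
Conditions: one flask: DMF-DMA (2 equiv), THF, 65 °C, evaporate; RuCl(p-cymene)[(R,R)-TsDPEN] (2 mol%), HCO2H/Et3N (5:2), EtOAc, 40 °C; then 3 M HCl, MeOH, 50 °C
Reagents that add atoms: N,N-dimethylformamide dimethyl acetal, COC(OC)N(C)C
Why: DMF-DMA aminomethylenates the doubly activated CH2 and the chelated 2-OH displaces Me2NH to close the chromone (cyclocondensation, ring 1), Noyori–Ikariya asymmetric transfer hydrogenation then reduces C2=C3 and, with dynamic kinetic resolution of the enolisable isoflavanone, the ketone on the face set by the (R,R) ligand to give the cis-(3R,4R) carbinol, and HCl/MeOH removes both MOM groups so that the 2'-OH captures the C4 benzylic cation (SN1) to close the cis-fused dihydrofuran (ring 2), which fixes C6a as R from the DKR and C11a as R by ring fusion while the electron-poor tosylate keeps the product from re-ionising.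

**Step 5**
Reactants: 11 (6aR,11aR)-9-hydroxy-6a,11a-dihydro-6H-[1]benzofuro[3,2-c]chromen-3-yl 4-methylbenzenesulfonate
Product: 12 (6aR,11aR)-9-[(3-methylbut-2-en-1-yl)oxy]-6a,11a-dihydro-6H-[1]benzofuro[3,2-c]chromen-3-yl 4-methylbenzenesulfonate
Conditions: prenyl bromide (1.2 equiv), K2CO3 (1.5 equiv), acetone, 56 °C
Reagents that add atoms: prenyl bromide (1-bromo-3-methylbut-2-ene), CC(C)=CCBr
Why: Williamson ether synthesis at the only free phenol, the other two ring oxygens being tied up as tosylate and as the pterocarpan ether; the stereocentres are not touched.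

**Step 6**
Reactants: 12 (6aR,11aR)-9-[(3-methylbut-2-en-1-yl)oxy]-6a,11a-dihydro-6H-[1]benzofuro[3,2-c]chromen-3-yl 4-methylbenzenesulfonate
Product: 13 (6aR,11aR)-9-hydroxy-8-(2-methylbut-3-en-2-yl)-6a,11a-dihydro-6H-[1]benzofuro[3,2-c]chromen-3-yl 4-methylbenzenesulfonate
Conditions: PhNEt2, 195 °C (sealed tube), 2 h
Reagents that add atoms: none
Why: Aromatic Claisen ([3,3]-sigmatropic) rearrangement transfers the allyl unit with inversion (prenyl to 1,1-dimethylallyl) to C8, the ortho position para to O11 and not flanked by two oxygens, and the neutral to basic medium leaves the tosylate and both stereocentres intact.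

**Step 7**
Reactants: 13 (6aR,11aR)-9-hydroxy-8-(2-methylbut-3-en-2-yl)-6a,11a-dihydro-6H-[1]benzofuro[3,2-c]chromen-3-yl 4-methylbenzenesulfonate
Product: 14 (6aR,11aR)-8-(2-methylbut-3-en-2-yl)-9-[(3-methylbut-2-en-1-yl)oxy]-6a,11a-dihydro-6H-[1]benzofuro[3,2-c]chromen-3-yl 4-methylbenzenesulfonate
Conditions: prenyl bromide (1.5 equiv), K2CO3 (2 equiv), DMF, 40 °C
Reagents that add atoms: prenyl bromide (1-bromo-3-methylbut-2-ene), CC(C)=CCBr
Why: Williamson ether synthesis of the hindered but only free phenol with a reactive allylic bromide in a dipolar aprotic solvent; no stereocentre is affected.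

**Step 8**
Reactants: 14 (6aR,11aR)-8-(2-methylbut-3-en-2-yl)-9-[(3-methylbut-2-en-1-yl)oxy]-6a,11a-dihydro-6H-[1]benzofuro[3,2-c]chromen-3-yl 4-methylbenzenesulfonate
Product: 17 Manuifolin D, via pterocarpan-3-ol 15 (not isolated), via p-quinone methide 16 (not isolated)
Conditions: NaOH (5 equiv), NaBH4 (10 equiv), EtOH/H2O (4:1), 80 °C; aq. NH4Cl
Reagents that add atoms: none
Why: Proposed new method: hydroxide cleaves the aryl sulfonate, the freed 3-phenoxide (para to C11a) expels the tethered B-ring aryloxide to give a p-quinone methide (E1cB), and borohydride adds irreversibly to its exocyclic carbon (1,6-reduction) before the C3–H can tautomerise, so C3 stays R and the prenyl ether and alkene are untouched; the closest known reaction type is the alkaline NaBH4 reduction of p-hydroxybenzyl alcohols and aryl ethers through quinone methides, together with the enzymatic pterocarpan-to-isoflavan reduction.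

**Compound list**
1 | 2,4-dihydroxyacetophenone | CC(=O)c1ccc(O)cc1O | starting material
2 | 4-acetyl-3-hydroxyphenyl 4-methylbenzenesulfonate | CC(=O)c1ccc(OS(=O)(=O)c2ccc(C)cc2)cc1O | intermediate
3 | 4-bromoresorcinol (4-bromobenzene-1,3-diol) | Oc1ccc(Br)c(O)c1 | starting material
4 | 1-bromo-2,4-bis(methoxymethoxy)benzene | COCOc1ccc(Br)c(OCOC)c1 | intermediate
5 | 4-{[2,4-bis(methoxymethoxy)phenyl]acetyl}-3-hydroxyphenyl 4-methylbenzenesulfonate (deoxybenzoin) | COCOc1ccc(CC(=O)c2ccc(OS(=O)(=O)c3ccc(C)cc3)cc2O)c(OCOC)c1 | intermediate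
6 | 4-{2-[2,4-bis(methoxymethoxy)phenyl]-3-(dimethylamino)prop-2-enoyl}-3-hydroxyphenyl 4-methylbenzenesulfonate (enaminone) | CN(C)C=C(C(=O)c1ccc(OS(=O)(=O)c2ccc(C)cc2)cc1O)c1ccc(OCOC)cc1OCOC | intermediate
7 | 3-[2,4-bis(methoxymethoxy)phenyl]-4-oxo-4H-chromen-7-yl 4-methylbenzenesulfonate (isoflavone) | COCOc1ccc(-c2coc3cc(OS(=O)(=O)c4ccc(C)cc4)ccc3c2=O)c(OCOC)c1 | intermediate
8 | rac-3-[2,4-bis(methoxymethoxy)phenyl]-4-oxochroman-7-yl 4-methylbenzenesulfonate (isoflavanone, racemising) | COCOc1ccc(C2COc3cc(OS(=O)(=O)c4ccc(C)cc4)ccc3C2=O)c(OCOC)c1 | intermediate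
9 | (3R,4R)-3-[2,4-bis(methoxymethoxy)phenyl]-4-hydroxychroman-7-yl 4-methylbenzenesulfonate (cis) | [C@@H]1(c2ccc(OCOC)cc2OCOC)COc2cc(OS(=O)(=O)c3ccc(C)cc3)ccc2[C@@H]1O | intermediate
10 | (3R,4R)-3-(2,4-dihydroxyphenyl)-4-hydroxychroman-7-yl 4-methylbenzenesulfonate | [C@@H]1(c2ccc(O)cc2O)COc2cc(OS(=O)(=O)c3ccc(C)cc3)ccc2[C@@H]1O | intermediate
11 | (6aR,11aR)-9-hydroxy-6a,11a-dihydro-6H-[1]benzofuro[3,2-c]chromen-3-yl 4-methylbenzenesulfonate | [C@@H]12COc3cc(OS(=O)(=O)c4ccc(C)cc4)ccc3[C@@H]1Oc1cc(O)ccc12 | intermediate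
12 | (6aR,11aR)-9-[(3-methylbut-2-en-1-yl)oxy]-6a,11a-dihydro-6H-[1]benzofuro[3,2-c]chromen-3-yl 4-methylbenzenesulfonate | [C@@H]12COc3cc(OS(=O)(=O)c4ccc(C)cc4)ccc3[C@@H]1Oc1cc(OCC=C(C)C)ccc12 | intermediate
13 | (6aR,11aR)-9-hydroxy-8-(2-methylbut-3-en-2-yl)-6a,11a-dihydro-6H-[1]benzofuro[3,2-c]chromen-3-yl 4-methylbenzenesulfonate | [C@@H]12COc3cc(OS(=O)(=O)c4ccc(C)cc4)ccc3[C@@H]1Oc1cc(O)c(C(C)(C)C=C)cc12 | intermediate
14 | (6aR,11aR)-8-(2-methylbut-3-en-2-yl)-9-[(3-methylbut-2-en-1-yl)oxy]-6a,11a-dihydro-6H-[1]benzofuro[3,2-c]chromen-3-yl 4-methylbenzenesulfonate | [C@@H]12COc3cc(OS(=O)(=O)c4ccc(C)cc4)ccc3[C@@H]1Oc1cc(OCC=C(C)C)c(C(C)(C)C=C)cc12 | intermediate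
15 | (6aR,11aR)-8-(2-methylbut-3-en-2-yl)-9-[(3-methylbut-2-en-1-yl)oxy]-6a,11a-dihydro-6H-[1]benzofuro[3,2-c]chromen-3-ol | [C@@H]12COc3cc(O)ccc3[C@@H]1Oc1cc(OCC=C(C)C)c(C(C)(C)C=C)cc12 | intermediate
16 | (3R)-3-{2-hydroxy-5-(2-methylbut-3-en-2-yl)-4-[(3-methylbut-2-en-1-yl)oxy]phenyl}-2,3-dihydro-7H-chromen-7-one (p-quinone methide) | O=C1C=C2OC[C@@H](c3cc(C(C)(C)C=C)c(OCC=C(C)C)cc3O)C=C2C=C1 | intermediate
17 | Manuifolin D, (3R)-3-{2-hydroxy-5-(2-methylbut-3-en-2-yl)-4-[(3-methylbut-2-en-1-yl)oxy]phenyl}chroman-7-ol | C=CC(C)(C)c1cc([C@@H]2COc3cc(O)ccc3C2)c(O)cc1OCC=C(C)C | target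

**Totals and risks**
Total step count: 8. Longest linear sequence: 7 (steps 1, 3, 4, 5, 6, 7, 8, from compound 1).

Step 4 (three events in one flask; ee and dr depend on the DKR running faster than reduction of the unwanted enantiomer). The fallback sets out from 7, isolated by aqueous work-up after the DMF-DMA stage, and comes back at 11; it sets C3 by reagent-controlled hydroboration of an alkene instead of DKR of a ketone. NaBH4 in EtOH/THF reduces 7 to the racemic diastereomer mixture 3-[2,4-bis(methoxymethoxy)phenyl]-4-hydroxychroman-7-yl 4-methylbenzenesulfonate F4. Mesylation and elimination (MsCl, Et3N, then DBU) give the isoflav-3-ene 3-[2,4-bis(methoxymethoxy)phenyl]-2H-chromen-7-yl 4-methylbenzenesulfonate F5. Asymmetric hydroboration with monoisopinocampheylborane (the enantiomer that delivers H to C3 on the face giving 3R), followed by NaBO3 oxidation, gives the trans carbinol (3R,4S)-3-[2,4-bis(methoxymethoxy)phenyl]-4-hydroxychroman-7-yl 4-methylbenzenesulfonate F6. 3 M HCl in MeOH then removes the MOM groups and closes the dihydrofuran by SN1 with inversion at C4 to the cis-fused 11; ee is upgraded by recrystallising 11 if needed.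

Step 8 (new use of quinone-methide reduction; the quinone methide could tautomerise to the achiral isoflav-3-ene and erode ee). The fallback sets out from 14 and comes back at 17; it replaces the anionic hydride pathway by cationic ionic hydrogenation. Mg in MeOH at rt removes the tosylate without heating the phenoxide, and the phenol 15 is isolated. Et3SiH (5 equiv) with TFA (5 equiv) in CH2Cl2 at −40 °C then ionises the now very labile p-hydroxybenzylic ether and the silane reduces the cation to 17; the low temperature is what should spare the prenyl ether.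

Step 3 (α-arylation of a ketone carrying a free ortho phenol and an aryl tosylate, with an electron-rich ortho-substituted bromide). The fallback sets out from 2 and 4 and comes back at 7; it makes the aryl–C3 bond by cross-coupling on a preformed chromone. Ketone 2 and DMF-DMA give the enaminone (E)-3-(dimethylamino)-1-[2-hydroxy-4-(tosyloxy)phenyl]prop-2-en-1-one F1, which I2 in CHCl3 cyclises with loss of dimethylamine to 3-iodo-4-oxo-4H-chromen-7-yl 4-methylbenzenesulfonate F2. Bromide 4 is converted by Miyaura borylation (B2pin2, Pd(dppf)Cl2, KOAc, dioxane) into 2-[2,4-bis(methoxymethoxy)phenyl]-4,4,5,5-tetramethyl-1,3,2-dioxaborolane F3. Suzuki–Miyaura coupling of F2 with F3 (Pd(PPh3)4, K2CO3, dioxane/H2O, 80 °C) gives isoflavone 7, which enters step 4 at its transfer-hydrogenation stage.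

**Further compounds**
F1 | step 3 | (E)-3-(dimethylamino)-1-[2-hydroxy-4-(tosyloxy)phenyl]prop-2-en-1-one | CN(C)/C=C/C(=O)c1ccc(OS(=O)(=O)c2ccc(C)cc2)cc1O
F2 | step 3 | 3-iodo-4-oxo-4H-chromen-7-yl 4-methylbenzenesulfonate | O=c1c(I)coc2cc(OS(=O)(=O)c3ccc(C)cc3)ccc12
F3 | step 3 | 2-[2,4-bis(methoxymethoxy)phenyl]-4,4,5,5-tetramethyl-1,3,2-dioxaborolane | COCOc1ccc(B2OC(C)(C)C(C)(C)O2)c(OCOC)c1
F4 | step 4 | 3-[2,4-bis(methoxymethoxy)phenyl]-4-hydroxychroman-7-yl 4-methylbenzenesulfonate (racemic diastereomer mixture) | COCOc1ccc(C2COc3cc(OS(=O)(=O)c4ccc(C)cc4)ccc3C2O)c(OCOC)c1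
F5 | step 4 | 3-[2,4-bis(methoxymethoxy)phenyl]-2H-chromen-7-yl 4-methylbenzenesulfonate | COCOc1ccc(C2=Cc3ccc(OS(=O)(=O)c4ccc(C)cc4)cc3OC2)c(OCOC)c1
F6 | step 4 | (3R,4S)-3-[2,4-bis(methoxymethoxy)phenyl]-4-hydroxychroman-7-yl 4-methylbenzenesulfonate | [C@@H]1(c2ccc(OCOC)cc2OCOC)COc2cc(OS(=O)(=O)c3ccc(C)cc3)ccc2[C@H]1O
F0 | step 8 | none | none
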